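**Retrosynthetic overview**
- The strategy rests on ring A of the flavanone. Its two fusion carbons carry O1 (on C8a) and the C4 carbonyl (on C4a), with further oxygens on C5 (next to C4a) and C7. An oxygen nucleophile and an acyl electrophile leave exactly this pattern when they add across the triple bond of a 3,5-dioxygenated benzyne.
- O1–C8a and C4–C4a are cut together. This gives a phloroglucinol-derived o-silylaryl triflate and an (S)-β-hydroxy ester that already holds C2, C3, C4, ring B and the flavone. Ring C is the only ring built, and it is built last.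
- The C5'–C6'' biaryl bond is cut next by Suzuki–Miyaura coupling. The hindered flavone is the 6-iodide, and ring B is the boronate and already carries the carbinol.
- C2 is set on the small ring B fragment by asymmetric transfer hydrogenation of an aryl β-keto ester, made by aldol addition and oxidation from 3-bromo-4,5-dihydroxybenzaldehyde.
- The flavone rings come intact from apigenin. All seven phenols travel as MOM ethers and are freed in the last step.

Key step: step 15

Assumption: the C5'–C6'' axis (three oxygen ortho substituents and one hydrogen) is taken as configurationally labile, since the SMILES gives no axial descriptor; MOM-protected biaryls may show as interconverting rotamers and are treated as single compounds.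

**Step 1**
Reactants: 1 apigenin
Product: 2 5-hydroxy-7-(methoxymethoxy)-2-[4-(methoxymethoxy)phenyl]-4H-chromen-4-one
Conditions: MOMCl (2.3 equiv), K2CO3, acetone, reflux
Reagents that add atoms: chloromethyl methyl ether (MOMCl), COCCl
Why: Williamson-type O-alkylation in which the 7- and 4'-phenoxides react, while the 5-OH is hydrogen-bonded to the C4 carbonyl and stays free under K2CO3.

**Step 2**
Reactants: 2 5-hydroxy-7-(methoxymethoxy)-2-[4-(methoxymethoxy)phenyl]-4H-chromen-4-one
Product: 3 5-hydroxy-6-iodo-7-(methoxymethoxy)-2-[4-(methoxymethoxy)phenyl]-4H-chromen-4-one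
Conditions: BnMe3N·ICl2 (1.05 equiv), CaCO3, CH2Cl2–MeOH, rt
Reagents that add atoms: benzyltrimethylammonium dichloroiodate, C[N+](C)(C)Cc1ccccc1.Cl[I-]Cl
Why: Electrophilic aromatic iodination, which in 5-hydroxy-7-alkoxyflavones goes ortho to the free 5-OH (C6) rather than to C8, with CaCO3 taking up HCl so that the MOM ethers last.

**Step 3**
Reactants: 3 5-hydroxy-6-iodo-7-(methoxymethoxy)-2-[4-(methoxymethoxy)phenyl]-4H-chromen-4-one
Product: 4 6-iodo-5,7-bis(methoxymethoxy)-2-[4-(methoxymethoxy)phenyl]-4H-chromen-4-one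
Conditions: NaH, MOMCl, DMF, 0 °C to rt
Reagents that add atoms: chloromethyl methyl ether (MOMCl), COCCl
Why: O-alkylation of the sodium phenoxide, in which full deprotonation breaks the chelate so that the hindered 5-oxygen is capped and the flavone half loses its last acidic proton before the aryne step.

**Step 4**
Reactants: 5 3-bromo-4,5-dihydroxybenzaldehyde
Product: 6 3-bromo-4,5-bis(methoxymethoxy)benzaldehyde
Conditions: MOMCl (2.5 equiv), i-Pr2NEt, CH2Cl2, 0 °C to rt
Reagents that add atoms: chloromethyl methyl ether (MOMCl), COCCl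
Why: Standard MOM ether formation on both catechol oxygens under amine base, which leaves the aldehyde and the C–Br bond alone.

**Step 5**
Reactants: 6 3-bromo-4,5-bis(methoxymethoxy)benzaldehyde
Product: 7 methyl (±)-3-[3-bromo-4,5-bis(methoxymethoxy)phenyl]-3-hydroxypropanoate
Conditions: LDA, MeOAc, THF, −78 °C; then 6; aq NH4Cl at −78 °C
Reagents that add atoms: methyl acetate, COC(C)=O
Why: Aldol addition of the lithium enolate of methyl acetate to a non-enolisable aryl aldehyde, where the carbinol centre forms racemic and is erased in step 6.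

**Step 6**
Reactants: 7 methyl (±)-3-[3-bromo-4,5-bis(methoxymethoxy)phenyl]-3-hydroxypropanoate
Product: 8 methyl 3-[3-bromo-4,5-bis(methoxymethoxy)phenyl]-3-oxopropanoate
Conditions: Dess–Martin periodinane (1.1 equiv), CH2Cl2, 0 °C to rt
Reagents that add atoms: none
Why: Dess–Martin oxidation of a benzylic β-hydroxy ester to the β-keto ester, run near neutrality with only a slight excess of oxidant so that C2 of the dicarbonyl is not oxidised further.

**Step 7**
Reactants: 8 methyl 3-[3-bromo-4,5-bis(methoxymethoxy)phenyl]-3-oxopropanoate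
Product: 9 methyl (S)-3-[3-bromo-4,5-bis(methoxymethoxy)phenyl]-3-hydroxypropanoate
Conditions: RuCl(p-cymene)[(S,S)-TsDPEN] (1 mol %), HCO2H–Et3N (5:2), CH2Cl2, 30 °C
Reagents that add atoms: none
Why: Noyori asymmetric transfer hydrogenation, in which the aryl group lies against the p-cymene ligand (CH/π contact) in the six-membered hydride and proton transfer state, so the (S,S) catalyst should give the (S) carbinol in the same sense as acetophenone gives (S)-1-phenylethanol, in a mild medium that spares the MOM ethers and C–Br.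

**Step 8**
Reactants: 9 methyl (S)-3-[3-bromo-4,5-bis(methoxymethoxy)phenyl]-3-hydroxypropanoate
Product: 10 methyl (S)-3-hydroxy-3-[3,4-bis(methoxymethoxy)-5-(4,4,5,5-tetramethyl-1,3,2-dioxaborolan-2-yl)phenyl]propanoate
Conditions: B2pin2, Pd(dppf)Cl2 (4 mol %), KOAc, 1,4-dioxane, 85 °C
Reagents that add atoms: bis(pinacolato)diboron, CC1(C)OB(B2OC(C)(C)C(C)(C)O2)OC1(C)C
Why: Miyaura borylation of an aryl bromide, in which the weak base KOAc tolerates the free alcohol and the ester and does not touch the stereocentre.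

**Step 9**
Reactants: 4 6-iodo-5,7-bis(methoxymethoxy)-2-[4-(methoxymethoxy)phenyl]-4H-chromen-4-one; 10 methyl (S)-3-hydroxy-3-[3,4-bis(methoxymethoxy)-5-(4,4,5,5-tetramethyl-1,3,2-dioxaborolan-2-yl)phenyl]propanoate
Product: 11 methyl (S)-3-hydroxy-3-{3,4-bis(methoxymethoxy)-5-[5,7-bis(methoxymethoxy)-2-(4-(methoxymethoxy)phenyl)-4-oxo-4H-chromen-6-yl]phenyl}propanoate
Conditions: Pd(OAc)2 (5 mol %), SPhos (10 mol %), K3PO4, toluene–H2O (10:1), 70 °C
Reagents that add atoms: none
Why: Suzuki–Miyaura coupling with the doubly ortho-oxygenated flavone as the iodide (easy oxidative addition to zerovalent palladium) and the less hindered ring B as the boronate, which avoids a 2,6-dialkoxyarylboronate prone to protodeboronation, while SPhos supports a biaryl with three ortho substituents.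

**Step 10**
Reactants: 12 phloroglucinol
Product: 13 3,5-bis(methoxymethoxy)phenol
Conditions: NaH (2.0 equiv), MOMCl (2.0 equiv), DMF, 0 °C; chromatography
Reagents that add atoms: chloromethyl methyl ether (MOMCl), COCCl
Why: Statistical double O-alkylation of a cheap threefold-symmetric triphenol, where the mono- and tri-ethers formed alongside are removed by chromatography and can be recycled.

**Step 11**
Reactants: 13 3,5-bis(methoxymethoxy)phenol
Product: 14 3,5-bis(methoxymethoxy)phenyl N-isopropylcarbamate
Conditions: i-PrNCO, Et3N (cat.), CH2Cl2, rt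
Reagents that add atoms: isopropyl isocyanate, CC(C)N=C=O
Why: Base-catalysed addition of the phenol to an isocyanate (carbamoylation), which installs a strong ortho-directing group that can later be removed under mild base.

**Step 12**
Reactants: 14 3,5-bis(methoxymethoxy)phenyl N-isopropylcarbamate
Product: 18 3,5-bis(methoxymethoxy)-2-(trimethylsilyl)phenyl N-isopropylcarbamate, via N-TBS carbamate 15 (not isolated), via 2-lithio N-TBS carbamate 16 (not isolated), via N-TBS 2-TMS carbamate 17 (not isolated)
Conditions: TBSOTf (1.05 equiv), TMEDA, Et2O, 0 °C to rt; n-BuLi (2.1 equiv), TMEDA, −78 °C; TMSCl, −78 °C to rt; aq citric acid work-up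
Reagents that add atoms: chlorotrimethylsilane, C[Si](C)(C)Cl; tert-butyldimethylsilyl triflate, CC(C)(C)[Si](C)(C)OS(=O)(=O)C(F)(F)F (its silyl group stays only in 15 to 17)
Why: Directed ortho-metalation, in which the temporarily N-silylated carbamate is the strongest director and cooperates with the neighbouring MOM ether, so lithiation should fall at C2 (equivalent to C6) rather than at C4 between the two MOM ethers, and TMSCl traps the aryllithium.

**Step 13**
Reactants: 18 3,5-bis(methoxymethoxy)-2-(trimethylsilyl)phenyl N-isopropylcarbamate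
Product: 20 3,5-bis(methoxymethoxy)-2-(trimethylsilyl)phenyl trifluoromethanesulfonate, via 2-silylphenol 19 (not isolated)
Conditions: Et2NH, DBU, MeCN, 40 °C; then PhNTf2, rt
Reagents that add atoms: N-phenylbis(trifluoromethanesulfonimide), O=S(=O)(N(c1ccccc1)S(=O)(=O)C(F)(F)F)C(F)(F)F
Why: E1cB cleavage of the N–H carbamate by DBU (the isocyanate is caught by Et2NH), followed by triflation of the phenoxide in the same flask with a mild triflyl donor that spares the aryl–silicon bond and the MOM ethers.

**Step 14**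
Reactants: 11 methyl (S)-3-hydroxy-3-{3,4-bis(methoxymethoxy)-5-[5,7-bis(methoxymethoxy)-2-(4-(methoxymethoxy)phenyl)-4-oxo-4H-chromen-6-yl]phenyl}propanoate
Product: 21 methyl (S)-3-(trimethylsilyloxy)-3-{3,4-bis(methoxymethoxy)-5-[5,7-bis(methoxymethoxy)-2-(4-(methoxymethoxy)phenyl)-4-oxo-4H-chromen-6-yl]phenyl}propanoate
Conditions: TMSCl, Et3N, CH2Cl2, 0 °C; non-acidic work-up, azeotropic drying with toluene
Reagents that add atoms: chlorotrimethylsilane, C[Si](C)(C)Cl
Why: O-silylation of the secondary alcohol, which replaces the only remaining O–H proton by a group that fluoride removes, so the alkoxide can later be released without strong base and without touching any bond at C2.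

**Step 15**
Reactants: 21 methyl (S)-3-(trimethylsilyloxy)-3-{3,4-bis(methoxymethoxy)-5-[5,7-bis(methoxymethoxy)-2-(4-(methoxymethoxy)phenyl)-4-oxo-4H-chromen-6-yl]phenyl}propanoate; 20 3,5-bis(methoxymethoxy)-2-(trimethylsilyl)phenyl trifluoromethanesulfonate
Product: 25 (S)-5,7-bis(methoxymethoxy)-2-{3,4-bis(methoxymethoxy)-5-[5,7-bis(methoxymethoxy)-2-(4-(methoxymethoxy)phenyl)-4-oxo-4H-chromen-6-yl]phenyl}chroman-4-one (hepta-MOM ether of the target), via 3,5-bis(methoxymethoxy)benzyne 22 (not isolated), via cesium alkoxide 23 (not isolated), via aryl anion 24 (not isolated)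
Conditions: 20 (1.5 equiv), dried CsF (1.3 equiv), 18-crown-6 (1.3 equiv), THF, 0 °C to rt; pH 7 phosphate buffer at 0 °C
Reagents that add atoms: none
Why: Proposed new method: fluoride removes the O-silyl group of 21 and the C-silyl group of 20, so alkoxide 23 and benzyne 22 meet in a medium without any O–H proton; 23 adds to the aryne carbon that becomes C8a (bond O1–C8a), and the aryl anion 24 left at C4a attacks the ester carbonyl and expels methoxide (bond C4–C4a). The closest known reaction types are the CsF-mediated annulation of methyl salicylates with arynes to xanthones (oxygen addition, then acylation of the aryl anion by the ester) and the O–H insertion of aliphatic alcohols into arynes; the new element is an aliphatic β-alkoxido ester with enolisable C3 hydrogens as the partner. Ring C closes in the second event as a 6-exo-trig acyl substitution, the first bond being intermolecular. No stereocentre is made, because the C2–O bond is never broken, so the (S) configuration of step 7 is carried through provided that retro-aldol cleavage of 23 and base-induced opening of 25 to the chalcone are held back. Both are addressed by the silicon balance: 23 exists only at low stationary concentration in equilibrium with 21, and with fluoride kept below the total silicon content the released methoxide should end as MeOSiMe3 by attack on 20 or 21 (each such event freeing the next benzyne or alkoxide) instead of enolising C3 of 25. The regioselectivity needed, oxygen at C8a and carbanion at C4a, comes from the alkoxy group on the future C5, whose inductive pull distorts the aryne and stabilises charge on the adjacent carbon, and this outweighs the weak opposite bias of the C7 oxygen.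

**Step 16**
Reactants: 25 (S)-5,7-bis(methoxymethoxy)-2-{3,4-bis(methoxymethoxy)-5-[5,7-bis(methoxymethoxy)-2-(4-(methoxymethoxy)phenyl)-4-oxo-4H-chromen-6-yl]phenyl}chroman-4-one
Product: 26 (S)-2-{3,4-dihydroxy-5-[5,7-dihydroxy-2-(4-hydroxyphenyl)-4-oxo-4H-chromen-6-yl]phenyl}-5,7-dihydroxychroman-4-one (CNP0176432.1)
Conditions: HCl (about 1 M) in MeOH, 35–40 °C, argon
Reagents that add atoms: none
Why: Acid-catalysed acetal exchange of all seven aryl MOM ethers with methanol, while opening of ring C to the chalcone is mainly a base-driven E1cB process, so dilute acid at mild temperature should leave C2 in place.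

**Compound list**
1 | apigenin | O=c1cc(-c2ccc(O)cc2)oc2cc(O)cc(O)c12 | starting material
2 | 5-hydroxy-7-(methoxymethoxy)-2-[4-(methoxymethoxy)phenyl]-4H-chromen-4-one | O=c1cc(-c2ccc(OCOC)cc2)oc2cc(OCOC)cc(O)c12 | intermediate
3 | 5-hydroxy-6-iodo-7-(methoxymethoxy)-2-[4-(methoxymethoxy)phenyl]-4H-chromen-4-one | O=c1cc(-c2ccc(OCOC)cc2)oc2cc(OCOC)c(I)c(O)c12 | intermediate
4 | 6-iodo-5,7-bis(methoxymethoxy)-2-[4-(methoxymethoxy)phenyl]-4H-chromen-4-one | O=c1cc(-c2ccc(OCOC)cc2)oc2cc(OCOC)c(I)c(OCOC)c12 | intermediate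
5 | 3-bromo-4,5-dihydroxybenzaldehyde | O=Cc1cc(O)c(O)c(Br)c1 | starting material
6 | 3-bromo-4,5-bis(methoxymethoxy)benzaldehyde | O=Cc1cc(OCOC)c(OCOC)c(Br)c1 | intermediate
7 | methyl (±)-3-[3-bromo-4,5-bis(methoxymethoxy)phenyl]-3-hydroxypropanoate | COC(=O)CC(O)c1cc(OCOC)c(OCOC)c(Br)c1 | intermediate
8 | methyl 3-[3-bromo-4,5-bis(methoxymethoxy)phenyl]-3-oxopropanoate | COC(=O)CC(=O)c1cc(OCOC)c(OCOC)c(Br)c1 | intermediate
9 | methyl (S)-3-[3-bromo-4,5-bis(methoxymethoxy)phenyl]-3-hydroxypropanoate | COC(=O)C[C@H](O)c1cc(OCOC)c(OCOC)c(Br)c1 | intermediate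
10 | methyl (S)-3-hydroxy-3-[3,4-bis(methoxymethoxy)-5-(4,4,5,5-tetramethyl-1,3,2-dioxaborolan-2-yl)phenyl]propanoate | COC(=O)C[C@H](O)c1cc(OCOC)c(OCOC)c(B2OC(C)(C)C(C)(C)O2)c1 | intermediate
11 | methyl (S)-3-hydroxy-3-{3,4-bis(methoxymethoxy)-5-[5,7-bis(methoxymethoxy)-2-(4-(methoxymethoxy)phenyl)-4-oxo-4H-chromen-6-yl]phenyl}propanoate | COC(=O)C[C@H](O)c1cc(OCOC)c(OCOC)c(-c2c(OCOC)cc3oc(-c4ccc(OCOC)cc4)cc(=O)c3c2OCOC)c1 | intermediate
12 | phloroglucinol | Oc1cc(O)cc(O)c1 | starting material
13 | 3,5-bis(methoxymethoxy)phenol | COCOc1cc(O)cc(OCOC)c1 | intermediate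
14 | 3,5-bis(methoxymethoxy)phenyl N-isopropylcarbamate | CC(C)NC(=O)Oc1cc(OCOC)cc(OCOC)c1 | intermediate
15 | 3,5-bis(methoxymethoxy)phenyl N-(tert-butyldimethylsilyl)-N-isopropylcarbamate | CC(C)N(C(=O)Oc1cc(OCOC)cc(OCOC)c1)[Si](C)(C)C(C)(C)C | intermediate (not isolated)
16 | 2-lithio derivative of 15 | [Li]c1c(OCOC)cc(OCOC)cc1OC(=O)N(C(C)C)[Si](C)(C)C(C)(C)C | intermediate (not isolated)
17 | 3,5-bis(methoxymethoxy)-2-(trimethylsilyl)phenyl N-(tert-butyldimethylsilyl)-N-isopropylcarbamate | CC(C)N(C(=O)Oc1cc(OCOC)cc(OCOC)c1[Si](C)(C)C)[Si](C)(C)C(C)(C)C | intermediate (not isolated)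
18 | 3,5-bis(methoxymethoxy)-2-(trimethylsilyl)phenyl N-isopropylcarbamate | CC(C)NC(=O)Oc1cc(OCOC)cc(OCOC)c1[Si](C)(C)C | intermediate
19 | 3,5-bis(methoxymethoxy)-2-(trimethylsilyl)phenol (present as its DBU salt) | Oc1cc(OCOC)cc(OCOC)c1[Si](C)(C)C | intermediate (not isolated)
20 | 3,5-bis(methoxymethoxy)-2-(trimethylsilyl)phenyl trifluoromethanesulfonate | C[Si](C)(C)c1c(OCOC)cc(OCOC)cc1OS(=O)(=O)C(F)(F)F | intermediate
21 | methyl (S)-3-(trimethylsilyloxy)-3-{3,4-bis(methoxymethoxy)-5-[5,7-bis(methoxymethoxy)-2-(4-(methoxymethoxy)phenyl)-4-oxo-4H-chromen-6-yl]phenyl}propanoate | COC(=O)C[C@H](O[Si](C)(C)C)c1cc(OCOC)c(OCOC)c(-c2c(OCOC)cc3oc(-c4ccc(OCOC)cc4)cc(=O)c3c2OCOC)c1 | intermediate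
22 | 3,5-bis(methoxymethoxy)benzyne (1,2-didehydro-3,5-bis(methoxymethoxy)benzene) | C1#CC(OCOC)=CC(OCOC)=C1 | intermediate (not isolated)
23 | cesium alkoxide of 11 | COC(=O)C[C@H]([O-])c1cc(OCOC)c(OCOC)c(-c2c(OCOC)cc3oc(-c4ccc(OCOC)cc4)cc(=O)c3c2OCOC)c1.[Cs+] | intermediate (not isolated)
24 | cesium aryl anion: (S)-β-aryloxy ester with the carbanion on the ring A carbon between O1-bearing C8a and C5 | COC(=O)C[C@@H](c1cc(OCOC)c(OCOC)c(-c2c(OCOC)cc3oc(-c4ccc(OCOC)cc4)cc(=O)c3c2OCOC)c1)Oc1cc(OCOC)cc(OCOC)[c-]1.[Cs+] | intermediate (not isolated)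
25 | (S)-5,7-bis(methoxymethoxy)-2-{3,4-bis(methoxymethoxy)-5-[5,7-bis(methoxymethoxy)-2-(4-(methoxymethoxy)phenyl)-4-oxo-4H-chromen-6-yl]phenyl}chroman-4-one | O=C1C[C@@H](c2cc(OCOC)c(OCOC)c(-c3c(OCOC)cc4oc(-c5ccc(OCOC)cc5)cc(=O)c4c3OCOC)c2)Oc2cc(OCOC)cc(OCOC)c21 | intermediate
26 | (S)-2-{3,4-dihydroxy-5-[5,7-dihydroxy-2-(4-hydroxyphenyl)-4-oxo-4H-chromen-6-yl]phenyl}-5,7-dihydroxychroman-4-one (CNP0176432.1) | O=C1C[C@@H](c2cc(O)c(O)c(-c3c(O)cc4oc(-c5ccc(O)cc5)cc(=O)c4c3O)c2)Oc2cc(O)cc(O)c21 | target

**Step count**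
Total step count: 16. Longest linear sequence: 9 steps (steps 4 to 9, then 14 to 16).

**Steps most likely to fail**

*Step 15.*
- The aryl anion may be protonated before it reaches the ester, either by a 1,5-proton shift from C3–H or by traces of water.
- The free alkoxide may fragment by retro-aldol cleavage or trigger β-elimination.
- Released methoxide may erode the configuration by opening ring C.
- The fallback sets out from 11 and 20 and uses known reactions only.
- The free alcohol 11 is submitted to the established O–H insertion of aliphatic alcohols into arynes (20, KF, 18-crown-6, THF, −20 °C). The aryl anion is then deliberately protonated, and C2 should stay untouched. This gives methyl (S)-3-[3,5-bis(methoxymethoxy)phenoxy]-3-aryl-propanoate F1, where aryl is the ring B–flavone unit of 11.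
- The same compound is what a proton-quenched key step would leave, so it can be salvaged from there.
- Me3SnOH in 1,2-dichloroethane at 60 °C cleaves the methyl ester without the β-elimination that hydroxide would cause. This gives (S)-3-[3,5-bis(methoxymethoxy)phenoxy]-3-aryl-propanoic acid F2.
- Trifluoroacetic anhydride in CH2Cl2 at 0 °C then closes C4–C4a by intramolecular Friedel–Crafts acylation.
- The two carbons ortho to O1 are equivalent, and the triply oxygen-activated ring A should outrun ring B. The sequence comes back to the route at 25.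

*Step 9.*
- Transmetalation to a doubly ortho-substituted arylpalladium is slow. Protodeboronation, hydrodeiodination, saponification or retro-aldol loss of the β-hydroxy ester may therefore win.
- The fallback sets out from 6 and 4 and moves the coupling ahead of the aldol unit, so that more forcing base and temperature can be used.
- Miyaura borylation of 6 gives 3,4-bis(methoxymethoxy)-5-(4,4,5,5-tetramethyl-1,3,2-dioxaborolan-2-yl)benzaldehyde F3.
- Suzuki–Miyaura coupling of this boronate with 4 gives the biaryl aldehyde 3,4-bis(methoxymethoxy)-5-[5,7-bis(methoxymethoxy)-2-(4-(methoxymethoxy)phenyl)-4-oxo-4H-chromen-6-yl]benzaldehyde F4.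
- The lithium enolate of methyl acetate at −78 °C adds to the aldehyde, which is far more electrophilic than the vinylogous ester carbonyl of the flavone. This gives the racemic β-hydroxy ester F5.
- Dess–Martin oxidation gives the biaryl β-keto ester F6.
- The transfer hydrogenation of step 7 with the same (S,S) catalyst brings the sequence back to the route at 11.

*Step 12.*
- Lithiation may fall at C4 between the two MOM ethers, or a MOM ether may be lost to the silyl triflate before the carbamate nitrogen is capped.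
- The fallback sets out from 13 and fixes the position with a halogen instead of a directing group.
- NBS in CH2Cl2 at low temperature brominates ortho to the free hydroxyl and gives 2-bromo-3,5-bis(methoxymethoxy)phenol F7. Any 4-bromo isomer is separated at this stage.
- Hexamethyldisilazane gives [2-bromo-3,5-bis(methoxymethoxy)phenoxy]trimethylsilane F8.
- n-BuLi at −78 °C triggers bromine–lithium exchange and a retro-Brook shift of silicon from oxygen to carbon, which gives the lithium salt of 19.
- Tf2O then converts this phenoxide into the triflate, and the sequence comes back to the route at 20.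

**Further compounds**
F1 | step 15 | methyl (S)-3-[3,5-bis(methoxymethoxy)phenoxy]-3-{3,4-bis(methoxymethoxy)-5-[5,7-bis(methoxymethoxy)-2-(4-(methoxymethoxy)phenyl)-4-oxo-4H-chromen-6-yl]phenyl}propanoate | COC(=O)C[C@@H](c1cc(OCOC)c(OCOC)c(-c2c(OCOC)cc3oc(-c4ccc(OCOC)cc4)cc(=O)c3c2OCOC)c1)Oc1cc(OCOC)cc(OCOC)c1
F2 | step 15 | (S)-3-[3,5-bis(methoxymethoxy)phenoxy]-3-{3,4-bis(methoxymethoxy)-5-[5,7-bis(methoxymethoxy)-2-(4-(methoxymethoxy)phenyl)-4-oxo-4H-chromen-6-yl]phenyl}propanoic acid | OC(=O)C[C@@H](c1cc(OCOC)c(OCOC)c(-c2c(OCOC)cc3oc(-c4ccc(OCOC)cc4)cc(=O)c3c2OCOC)c1)Oc1cc(OCOC)cc(OCOC)c1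
F3 | step 9 | 3,4-bis(methoxymethoxy)-5-(4,4,5,5-tetramethyl-1,3,2-dioxaborolan-2-yl)benzaldehyde | O=Cc1cc(OCOC)c(OCOC)c(B2OC(C)(C)C(C)(C)O2)c1
F4 | step 9 | 3,4-bis(methoxymethoxy)-5-[5,7-bis(methoxymethoxy)-2-(4-(methoxymethoxy)phenyl)-4-oxo-4H-chromen-6-yl]benzaldehyde | O=Cc1cc(OCOC)c(OCOC)c(-c2c(OCOC)cc3oc(-c4ccc(OCOC)cc4)cc(=O)c3c2OCOC)c1
F5 | step 9 | methyl (±)-3-hydroxy-3-{3,4-bis(methoxymethoxy)-5-[5,7-bis(methoxymethoxy)-2-(4-(methoxymethoxy)phenyl)-4-oxo-4H-chromen-6-yl]phenyl}propanoate | COC(=O)CC(O)c1cc(OCOC)c(OCOC)c(-c2c(OCOC)cc3oc(-c4ccc(OCOC)cc4)cc(=O)c3c2OCOC)c1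
F6 | step 9 | methyl 3-oxo-3-{3,4-bis(methoxymethoxy)-5-[5,7-bis(methoxymethoxy)-2-(4-(methoxymethoxy)phenyl)-4-oxo-4H-chromen-6-yl]phenyl}propanoate | COC(=O)CC(=O)c1cc(OCOC)c(OCOC)c(-c2c(OCOC)cc3oc(-c4ccc(OCOC)cc4)cc(=O)c3c2OCOC)c1
F7 | step 12 | 2-bromo-3,5-bis(methoxymethoxy)phenol | Oc1cc(OCOC)cc(OCOC)c1Br
F8 | step 12 | [2-bromo-3,5-bis(methoxymethoxy)phenoxy]trimethylsilane | C[Si](C)(C)Oc1cc(OCOC)cc(OCOC)c1Br
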